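The runs were generated by integration from invented constants, noise included.

Watch E, not the clock. These are the charges, the readings and the question.

| flask | X | E | D | remark | time |
|---|---|---|---|---|---|
| east | 2.2 mM | 1.3 equiv | 0.3 mol% | run made earlier |  |
| north-west | 17 mM | 1.3 equiv | 0.3 mol% | run made earlier |  |
| north-east | 96 mM | 1.3 equiv | 0.3 mol% | run made earlier |  |
| Thursday's | 3.0 mM | 1.30 equiv | 0.3 mol% |  | 10 h |
| Saturday's | 10 mM | 1.30 equiv | 0.3 mol% |  | 10 h |
| Friday's | 30 mM | 1.30 equiv | 0.3 mol% |  | 10 h |
| Tuesday's | 100 mM | 1.30 equiv | 0.3 mol% |  | 10 h |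

| east: time / h | east: Q / % | north-west: time / h | north-west: Q / % | north-east: time / h | north-east: Q / % |
|---|---|---|---|---|---|
| 1.33 | 1.8 | 0.667 | 6.2 | 0.667 | 12.2 |
| 3.00 | 4.7 | 2.00 | 15.0 | 2.00 | 24.4 |
| 4.00 | 6.1 | 3.00 | 19.1 | 3.00 | 25.9 |
| 6.00 | 8.6 | 5.00 | 24.9 | 5.00 | 18.5 |
| 8.00 | 11.1 | 8.00 | 25.3 | 8.00 | 15.1 |

(each reading ± 0.3 percentage points)

- "hardly changes" means that all values lie within two and a half points (for a concentration: within two and a half percent of the largest)

* amount of Q at the end, in percent of the X charged for Thursday's, Saturday's, Friday's, Tuesday's, in this order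
* how the row runs (hardly changes / rises all the way / falls all the way / rises, then falls / falls, then rises)

I build the flask up one process at a time. Let f be the fraction of its own charge of E still left, w the equivalents charged, and u the fraction of the X charged that has turned over, each X taking one E, so that f is one minus u over w.

First the main step. The dilute east run turns over 0.0157 h⁻¹ at 2.2 mM, and I let that grow with concentration. The north-east run makes 0.183 h⁻¹ over its first 0.667 h, and I take this reading as the ceiling. Joining the ends by adding reciprocal rates, then running for 10 h, gives u of 19.1%, 51.3%, 98.5% and, capped at the charge, 100%. Without a loss, Q equals u, and the row rises.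

Now the loss of Q. The north-west run reads 25.3% at 8.00 h and the north-east run 25.9% at 3.00 h, so two very different concentrations give readings of nearly the same height at different times. I therefore suppose that the spending of E and the loss of Q run on the same free D, which cancels D and time from their ratio. Then, at fixed w and S, Q follows from f: Q is w times the difference between f and f to the power S, divided by S less one.

Then the end. X is the limiting reagent, so f stands at 23.1% when u reaches one, and the rule stops there. Reading 15.1% at 8.00 h in the north-east run as that end gives S near 2.99. Keeping the small power term gives 2.88, the selectivity factor S, the ratio of the fractional loss of Q to the fractional spending of E. The top of the curve then lies at f of 57.0% with Q at 25.7%.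

So my row is 15.3%, 25.6%, 15.6%, 15.0%.

The forecast gives 16%, 25%, 18%, 13%, with the shape rises, then falls, on the ground that “the curves should collapse on one time-scaled curve”.

Thursday's, Saturday's, Friday's and Tuesday's flasks give 16.3%, 25.8%, 17.4%, 14.8%, with the shape rises, then falls.

    E + D → Z (k = 35.0 M⁻¹ min⁻¹)
    X + Z → L (k = 15000 M⁻¹ min⁻¹)
    L → D + Q (k = 1.70 min⁻¹)
    D + Q → D + J (k = 100 M⁻¹ min⁻¹)
    X ⇌ G (K = 0.210, k = 0.0230 min⁻¹)

Thursday's flask holds 13.8% as G at 10.0 h, a form absent from my reckoning, yet that step makes no difference to Thursday's Q. With S at 2.88, the 59.5% of E in Saturday's flask at 10.0 h gives Q of 25.6%, and the flask holds 25.8%. The 28.9% of E in Tuesday's flask at 5.00 h gives 18.0%, and that flask holds 18.2%.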